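# Proposed synthesis of 5,7-dihydroxy-3-methoxy-4'-prenyloxyflavone (11)

## Analysis of the target

The target 11 is a flavone. Benzo ring A carries free hydroxyls at C5 and C7 and is fused to the 4-pyranone ring C, whose C3 bears a methoxy group and whose C2 bears ring B, a para-substituted phenyl with a 3-methylbut-2-enyl (prenyl) ether at O4'. There is no stereocentre, and the prenyl double bond carries two identical methyl groups, so no configuration has to be set.

The delicate function is the aryl prenyl ether. Acid ionises it to a phenol and an allyl cation, strong heating triggers Claisen rearrangement, and hydrogenation, halogens and electrophilic oxidants attack its alkene. The pyranone can add hard nucleophiles at C2, and the ring A phenols are easily oxidised.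

The real difficulty is the pattern on four oxygens: O3 methylated, O4' prenylated, O5 and O7 free. O7 is the most acidic and most easily alkylated hydroxyl of a flavone, so this pattern cannot be written onto a preformed polyphenol, and each oxygen has to arrive already in its final form. Ring C must therefore be closed late, from a ring A piece and a ring B piece, under conditions that are neither acidic nor very hot.

The strategy rests on reading the C2=C3 unit of ring C, with aryl on C2 and methoxy on C3, as the two carbons of the aryl methoxy alkyne 9. The remaining ring C atoms C4 and O1, together with ring A, are the formyl carbon and one ortho phenol oxygen of the salicylaldehyde 2. The two hydroxyls flanking the formyl group of 1 are equivalent, so either may become O1 and the other becomes O5.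

## Retrosynthetic reasoning

**11 ⇒ 10.** The two O–acyl bonds at O5 and O7 are cut first. Ring A needs protection during ring closure, and the protecting groups must come off without acid, heat or hydrogen because of the prenyl ether. Aryl pivalates meet this: they are cleaved by base-mediated transesterification, they survive a neutral-to-basic metal-catalysed step at about 90 °C, and as electron-withdrawing groups they make ring A less prone to oxidation. The forward step has only to cleave two aryl esters without touching ring C.

**10 ⇒ 2 + 9.** Ring C is cut at C3–C4 and at O1–C2. This divides the flavone into a salicylaldehyde (2) and an alkyne (9), each already carrying its oxygen substituents in final form. Both ring C bonds are then made in one operation, with no open-chain diketone or chalcone in between and no acid-promoted cyclodehydration. Cutting at C2–C1' or at C4–C4a would require a preformed pyranone or a Friedel–Crafts-type acylation and would bring back the problem of differentiating the phenols. The forward reaction has to activate the formyl C–H bond of 2 under direction of its one free phenol, insert 9 with the aryl-bearing carbon ending at C2 and the methoxy-bearing carbon at C3, close the ring by C–O bond formation, and do so without acid, since 9 is an acid-sensitive ynol ether.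

**9 ⇒ 5 + 8 (from 6 via 7).** The C(sp)–C(aryl) bond of 9 is cut. Forming the O–C(sp) bond instead has no reliable counterpart, whereas coupling an alkynyl metal with an aryl iodide is dependable. The free terminal ynol ether is volatile and awkward to handle, so its lithium and zinc acetylides 7 and 8 are made in the flask from the stable acetal 6 by double elimination and used directly. The forward reaction is a palladium-catalysed cross-coupling of 8 with 5 near room temperature, followed by isolation of 9 without contact with acid.

**5 ⇒ 3 + 4.** The O4'–CH2 bond is cut. Iodophenol 3 has a single hydroxyl, so alkylation with 4 needs no selectivity, and the choice between O4' and O7 never arises later. The iodide is the handle for the coupling above.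

**2 ⇒ 1.** Two O–acyl bonds are cut. In 1 the para hydroxyl and one ortho hydroxyl are free to react, while the second ortho hydroxyl is locked in a hydrogen bond to the formyl oxygen. Two equivalents of a bulky acylating agent should therefore stop at 2, leaving exactly the phenol needed as directing group and future O1. The symmetry of 1 means only one bis-ester of this type exists.

## Alternatives that were turned down

**Alternative 1: C4 from carbon monoxide by carbonylative α-arylation.**
- Disconnection: C4a–C4 and C3–C4 are cut, and C4 is supplied by carbon monoxide A4. The other components are 2-iodo-1,3,5-tris(methoxymethoxy)benzene A2 and 2-methoxy-1-[4-(3-methylbut-2-enyloxy)phenyl]ethanone A3.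
- Forward key step: a zerovalent palladium catalyst with a bidentate phosphine joins A2, A4 and the sodium enolate of A3 to the racemic diketone 2-methoxy-1-[4-(3-methylbut-2-enyloxy)phenyl]-3-[2,4,6-tris(methoxymethoxy)phenyl]propane-1,3-dione A1. Acetal removal and cyclodehydration then form O1–C2.
- For: three simple components; carbonylative α-arylation of ketone enolates is an established reaction type; the sense of ring closure is fixed by connectivity; the stereocentre of A1 is erased on aromatisation.
- Against: A2 is very electron-rich and flanked by two ortho alkoxy groups, so oxidative addition and CO insertion are slow, and direct arylation without A4 or O-acylation of the enolate can compete. A1 is more acidic than A3 and consumes base. The key step builds only the open chain. Closing ring C and removing three acetals both need acid, which is the condition under which the prenyl ether of ring B ionises.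
- Comparison: on precedent for the substrate class and on regiochemical certainty this route is stronger. The chosen route offers ring closure and both ring C bonds in one non-acidic step, a base-labile end game, and five operations against roughly six to seven.

**Alternative 2: one-carbon methoxy ylide linchpin with intramolecular ester Wittig closure.**
- Disconnection: C3 comes from methoxymethylenetriphenylphosphorane A7; C3–C4 and C2=C3 are cut. The ring A component is 2,4,6-tris[4-(3-methylbut-2-enyloxy)benzoyloxy]benzoyl chloride A6.
- Forward key step: A6 acylates A7, and the resulting acyl ylide attacks an ortho ester carbonyl to give 3-methoxy-4'-prenyloxy-5,7-bis[4-(3-methylbut-2-enyloxy)benzoyloxy]flavone A5. Base-mediated removal of the two remaining aroyl esters finishes the synthesis.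
- For: all three ring A oxygens carry the same acyl group, so no selective protection is needed (simpler than step 1 here); C2 can only arise from an ester carbonyl, so there is no regiochemical question; the end game is as mild as the chosen one.
- Against: three ring B acyl units are spent to install one. A6 derives from 2,4,6-trihydroxybenzoic acid A8, which decarboxylates easily, and the acidic by-product of acid chloride formation endangers three prenyl ethers. A7 is a strongly basic, non-stabilised ylide that can attack the three aryl esters as well as the acid chloride, and a second equivalent is consumed as base. The closing Wittig must make a tetrasubstituted alkene from a methoxy-substituted ylide carbon and a weakly electrophilic, doubly ortho-flanked ester carbonyl. A stoichiometric phosphine oxide is formed.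
- Comparison: stronger on regiochemical certainty and on avoiding selective protection. The chosen route offers a catalytic ring closure, no sacrificial ring B units and no strongly basic reagent near aryl esters.

**Alternative 3: Mentzer thermal condensation.**
- Disconnection: C4–C4a and O1–C2 are cut between phloroglucinol A11 and racemic ethyl 3-(4-benzyloxyphenyl)-2-methoxy-3-oxopropanoate A10.
- Forward key step: heating the two neat to roughly 250 °C causes C-acylation and cyclodehydration to 4'-benzyloxy-5,7-dihydroxy-3-methoxyflavone A9.
- For: by far the shortest access to the ring system; no protecting groups on ring A; the threefold symmetry of A11 removes any regiochemical question. On step count to the flavone core it is stronger than the chosen route.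
- Against: a prenyl aryl ether cannot survive that temperature, hence the benzyl placeholder in A9. After hydrogenolysis to 5,7-dihydroxy-2-(4-hydroxyphenyl)-3-methoxychromen-4-one A12, alkylation with 4 would hit the more acidic O7 before O4', so ring A protection returns and three to four steps are added. Thermal condensations of this kind are forcing and prone to charring.
- Comparison: the chosen route carries the prenyl ether from 5 onward under mild conditions and never has to distinguish O4' from O7, at the cost of a less precedented key step.

Key step: step 4

## Route

Step 1
Reactants: 1 2,4,6-trihydroxybenzaldehyde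
Product: 2 2-hydroxy-4,6-bis(pivaloyloxy)benzaldehyde
Conditions: PivCl (2.05 equiv), Et3N (2.2 equiv), THF, −10 °C to 0 °C
Reagents that add atoms: pivaloyl chloride, CC(C)(C)C(=O)Cl
Why: Chemoselective O-acylation: the para hydroxyl and one ortho hydroxyl react, while the last ortho hydroxyl is held in a six-membered hydrogen bond to the formyl oxygen and is too poor a nucleophile for the bulky acyl chloride without an acyl-transfer catalyst. The two ortho hydroxyls of 1 are equivalent, so a single bis-ester results.

Step 2
Reactants: 3 4-iodophenol; 4 1-bromo-3-methylbut-2-ene (prenyl bromide)
Product: 5 1-iodo-4-(3-methylbut-2-enyloxy)benzene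
Conditions: K2CO3, acetone, rt
Reagents that add atoms: none
Why: Williamson ether synthesis: the phenoxide displaces bromide at the unhindered primary allylic carbon (SN2), and the aryl iodide is inert to these conditions.

Step 3
Reactants: 5 1-iodo-4-(3-methylbut-2-enyloxy)benzene; 6 2-chloro-1,1-dimethoxyethane (chloroacetaldehyde dimethyl acetal)
Product: 9 1-(methoxyethynyl)-4-(3-methylbut-2-enyloxy)benzene, via methoxyethynyllithium 7 (not isolated), via methoxyethynylzinc chloride 8 (not isolated)
Conditions: 6 (1.5 equiv), LiNEt2 (4.5 equiv), THF, 0 °C; ZnCl2 (1.7 equiv), 0 °C to rt; then 5, Pd(PPh3)4 (5 mol %), rt to 45 °C; aq. NaHCO3 work-up, Et3N-treated silica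
Reagents that add atoms: none
Why: Two base-induced β-eliminations (of hydrogen chloride and of methanol) and a final deprotonation convert 6 into acetylide 7, a standard entry to methoxyethynyl metal reagents, and ZnCl2 gives 8. Negishi coupling (oxidative addition of the aryl iodide to zerovalent palladium, transmetalation, reductive elimination) then forms the C(sp)–C(sp2) bond, as known for alkoxyethynylzinc halides with aryl iodides. The prenyl ether is inert, and the basic work-up protects the acid-sensitive ynol ether.

Step 4
Reactants: 2 2-hydroxy-4,6-bis(pivaloyloxy)benzaldehyde; 9 1-(methoxyethynyl)-4-(3-methylbut-2-enyloxy)benzene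
Product: 10 3-methoxy-4'-(3-methylbut-2-enyloxy)-5,7-bis(pivaloyloxy)flavone
Conditions: 9 (1.3 equiv), [Cp*RhCl2]2 (2.5 mol %), Ag2CO3 (1.2 equiv), CsOPiv (20 mol %), 4 Å MS, toluene, 90 °C, Ar
Reagents that add atoms: none
Why: Proposed new method: the closest known reaction type is the rhodium-catalysed oxidative coupling of salicylaldehydes with internal diaryl and alkyl aryl alkynes to 2,3-disubstituted chromones, and the new element is an ynol ether as the alkyne; mechanistically the phenoxide of 2 binds trivalent rhodium and directs carboxylate-assisted cleavage of the formyl C–H bond to a five-membered acyl rhodacycle, alkyne 9 inserts into the rhodium–acyl bond (forming C3–C4) to give a seven-membered oxa-rhodacycle, and C–O reductive elimination forms O1–C2 and releases monovalent rhodium, which Ag2CO3 reoxidises. Ring C is thus closed in a formal (4+2) annulation whose ring-closing event is reductive elimination from the metallacycle rather than a polar 6-endo attack, so no 5-exo closure to an aurone competes. No stereocentre is created. The selectivity the step needs is the orientation of insertion, and two substrate features point the same way: the aryl-substituted alkyne carbon is the one that prefers to sit on rhodium, as in the known reactions of alkyl aryl alkynes, and the oxygen-substituted carbon is the electrophilic end of the polarised ynol ether and accepts the migrating acyl group, which places aryl on C2 and methoxy on C3. Only one hydroxyl is free in 2, so the directing phenoxide and hence O1 are unambiguous, and the pivalates lower the electron density of ring A enough to shield it from the silver oxidant. The methyl ynol ether has no β-hydrogen in its alkyl group and cannot collapse to a ketene by retro-ene elimination at 90 °C, while the basic carbonate oxidant, the absence of free carboxylic acid and the molecular sieves are chosen to suppress hydration and acid addition across the triple bond. The prenyl ether and both aryl pivalates should be inert to these neutral-to-basic, non-nucleophilic conditions.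

Step 5
Reactants: 10 3-methoxy-4'-(3-methylbut-2-enyloxy)-5,7-bis(pivaloyloxy)flavone
Product: 11 5,7-dihydroxy-3-methoxy-4'-(3-methylbut-2-enyloxy)flavone
Conditions: K2CO3, MeOH, rt; then aq. citric acid to pH 5
Reagents that add atoms: none
Why: Base-mediated transesterification (methanolysis) of two aryl pivalates: the phenoxides at O5 and O7 are good leaving groups because they are conjugated with the C4 carbonyl, so ester cleavage should outrun any attack on the pyranone. The prenyl ether, the C3 methyl ether and ring C are stable to K2CO3 in methanol at room temperature.

## Compound list

1 | 2,4,6-trihydroxybenzaldehyde | O=Cc1c(O)cc(O)cc1O | starting material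
2 | 2-hydroxy-4,6-bis(pivaloyloxy)benzaldehyde | O=Cc1c(O)cc(OC(=O)C(C)(C)C)cc1OC(=O)C(C)(C)C | intermediate
3 | 4-iodophenol | Oc1ccc(I)cc1 | starting material
4 | 1-bromo-3-methylbut-2-ene (prenyl bromide) | CC(C)=CCBr | starting material
5 | 1-iodo-4-(3-methylbut-2-enyloxy)benzene | CC(C)=CCOc1ccc(I)cc1 | intermediate
6 | 2-chloro-1,1-dimethoxyethane (chloroacetaldehyde dimethyl acetal) | COC(CCl)OC | starting material
7 | methoxyethynyllithium | [Li]C#COC | intermediate
8 | methoxyethynylzinc chloride | Cl[Zn]C#COC | intermediate
9 | 1-(methoxyethynyl)-4-(3-methylbut-2-enyloxy)benzene | COC#Cc1ccc(OCC=C(C)C)cc1 | intermediate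
10 | 3-methoxy-4'-(3-methylbut-2-enyloxy)-5,7-bis(pivaloyloxy)flavone | COc1c(-c2ccc(OCC=C(C)C)cc2)oc2cc(OC(=O)C(C)(C)C)cc(OC(=O)C(C)(C)C)c2c1=O | intermediate
11 | 5,7-dihydroxy-3-methoxy-4'-(3-methylbut-2-enyloxy)flavone | COc1c(-c2ccc(OCC=C(C)C)cc2)oc2cc(O)cc(O)c2c1=O | target

## Step count and least certain steps

Total step count: 5. Longest linear sequence: 4 steps (3 → 5 → 9 → 10 → 11, steps 2 to 5); the ring A branch (1 → 2) joins at step 4.

**Step 4 (key step, bears the label).**
- What may go wrong: the ynol ether may be consumed before it inserts, by hydration, by addition of the phenol O–H of 2 across the triple bond under rhodium or silver activation, or by oligomerisation. Insertion may occur in the reversed orientation. The acyl rhodium intermediate may decarbonylate.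
- Fallback (known chemistry), from 5 and 2, returning at 10: iodide 5 would undergo iodine–magnesium exchange with iPrMgCl·LiCl (THF, −20 °C), and the aryl Grignard reagent would be acylated with N,2-dimethoxy-N-methylacetamide to give 2-methoxy-1-[4-(3-methylbut-2-enyloxy)phenyl]ethanone F1 (the same ketone as A3). Its lithium enolate (LiN(SiMe3)2, THF, −78 °C) would be added to aldehyde 2, whose phenol is first converted to the lithium phenoxide with one further equivalent of LiN(SiMe3)2. A cold acetic acid quench, to forestall migration of the ortho pivaloyl group to the new alkoxide, should give the aldol adduct 3-hydroxy-3-[2-hydroxy-4,6-bis(pivaloyloxy)phenyl]-2-methoxy-1-[4-(3-methylbut-2-enyloxy)phenyl]propan-1-one F2 as a mixture of diastereomers; this is harmless because both stereocentres are lost later. Dess–Martin oxidation (NaHCO3-buffered CH2Cl2) would give the racemic diketone 1-[2-hydroxy-4,6-bis(pivaloyloxy)phenyl]-2-methoxy-3-[4-(3-methylbut-2-enyloxy)phenyl]propane-1,3-dione F3. Cyclodehydration of its free ortho phenol onto the ring B ketone (catalytic pyridinium p-toluenesulfonate, toluene, 60 °C), the closing stage of a Baker–Venkataraman flavone synthesis, would deliver 10.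

**Step 1.**
- What may go wrong: acylation may not stop cleanly at the bis-ester; under- and over-acylation would give mixtures that are hard to separate, because the chelated hydroxyl is deactivated but not inert.
- Fallback, from 1, returning at 11: the protecting-group class is changed. Treating 1 with iPr3SiCl (2.1 equiv) and imidazole in CH2Cl2 should give 2-hydroxy-4,6-bis(triisopropylsilyloxy)benzaldehyde F4, since the much bulkier silyl chloride discriminates more sharply against the chelated, flanked hydroxyl. F4 would be annulated with 9 under the conditions of step 4 to give 3-methoxy-4'-(3-methylbut-2-enyloxy)-5,7-bis(triisopropylsilyloxy)flavone F5. Bu4NF buffered with acetic acid (THF, 0 °C) would then remove both silyl groups and give 11.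

**Step 3.**
- What may go wrong: elimination of 6 to 7 may be incomplete; 8 may be protonated by the diethylamine present; transmetalation may be slow because the zinc also carries amide and alkoxide ligands; 9 may be lost by hydration during work-up or chromatography.
- Fallback, from 6 and 5, returning at 9: acetylide 7 would be generated from 6 as in step 3 and quenched with Bu3SnCl to give tributyl(methoxyethynyl)stannane F6, an isolable reagent that can be distilled and assayed. Stille coupling of F6 with 5 (PdCl2(PPh3)2, Et4NCl, DMF, 60 °C), the known route to aryl alkoxyalkynes from alkoxyethynylstannanes, would give 9 under neutral conditions.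

## Further compounds

F1 | step 4 | 2-methoxy-1-[4-(3-methylbut-2-enyloxy)phenyl]ethanone | COCC(=O)c1ccc(OCC=C(C)C)cc1
F2 | step 4 | 3-hydroxy-3-[2-hydroxy-4,6-bis(pivaloyloxy)phenyl]-2-methoxy-1-[4-(3-methylbut-2-enyloxy)phenyl]propan-1-one (racemic mixture of diastereomers) | COC(C(O)c1c(O)cc(OC(=O)C(C)(C)C)cc1OC(=O)C(C)(C)C)C(=O)c1ccc(OCC=C(C)C)cc1
F3 | step 4 | 1-[2-hydroxy-4,6-bis(pivaloyloxy)phenyl]-2-methoxy-3-[4-(3-methylbut-2-enyloxy)phenyl]propane-1,3-dione (racemic) | COC(C(=O)c1c(O)cc(OC(=O)C(C)(C)C)cc1OC(=O)C(C)(C)C)C(=O)c1ccc(OCC=C(C)C)cc1
F4 | step 1 | 2-hydroxy-4,6-bis(triisopropylsilyloxy)benzaldehyde | O=Cc1c(O)cc(O[Si](C(C)C)(C(C)C)C(C)C)cc1O[Si](C(C)C)(C(C)C)C(C)C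
F5 | step 1 | 3-methoxy-4'-(3-methylbut-2-enyloxy)-5,7-bis(triisopropylsilyloxy)flavone | COc1c(-c2ccc(OCC=C(C)C)cc2)oc2cc(O[Si](C(C)C)(C(C)C)C(C)C)cc(O[Si](C(C)C)(C(C)C)C(C)C)c2c1=O
F6 | step 3 | tributyl(methoxyethynyl)stannane | COC#C[Sn](CCCC)(CCCC)CCCC
A1 | alternative 1 | 2-methoxy-1-[4-(3-methylbut-2-enyloxy)phenyl]-3-[2,4,6-tris(methoxymethoxy)phenyl]propane-1,3-dione (racemic) | COCOc1cc(OCOC)c(C(=O)C(OC)C(=O)c2ccc(OCC=C(C)C)cc2)c(OCOC)c1
A2 | alternative 1 | 2-iodo-1,3,5-tris(methoxymethoxy)benzene | COCOc1cc(OCOC)c(I)c(OCOC)c1
A3 | alternative 1 | 2-methoxy-1-[4-(3-methylbut-2-enyloxy)phenyl]ethanone | COCC(=O)c1ccc(OCC=C(C)C)cc1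
A4 | alternative 1 | carbon monoxide | [C-]#[O+]
A5 | alternative 2 | 3-methoxy-4'-prenyloxy-5,7-bis[4-(3-methylbut-2-enyloxy)benzoyloxy]flavone | COc1c(-c2ccc(OCC=C(C)C)cc2)oc2cc(OC(=O)c3ccc(OCC=C(C)C)cc3)cc(OC(=O)c3ccc(OCC=C(C)C)cc3)c2c1=O
A6 | alternative 2 | 2,4,6-tris[4-(3-methylbut-2-enyloxy)benzoyloxy]benzoyl chloride | O=C(Cl)c1c(OC(=O)c2ccc(OCC=C(C)C)cc2)cc(OC(=O)c2ccc(OCC=C(C)C)cc2)cc1OC(=O)c1ccc(OCC=C(C)C)cc1
A7 | alternative 2 | methoxymethylenetriphenylphosphorane | COC=P(c1ccccc1)(c1ccccc1)c1ccccc1
A8 | alternative 2 | 2,4,6-trihydroxybenzoic acid | O=C(O)c1c(O)cc(O)cc1O
A9 | alternative 3 | 4'-benzyloxy-5,7-dihydroxy-3-methoxyflavone | COc1c(-c2ccc(OCc3ccccc3)cc2)oc2cc(O)cc(O)c2c1=O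
A10 | alternative 3 | ethyl 3-(4-benzyloxyphenyl)-2-methoxy-3-oxopropanoate (racemic) | CCOC(=O)C(OC)C(=O)c1ccc(OCc2ccccc2)cc1
A11 | alternative 3 | phloroglucinol | Oc1cc(O)cc(O)c1
A12 | alternative 3 | 5,7-dihydroxy-2-(4-hydroxyphenyl)-3-methoxychromen-4-one | COc1c(-c2ccc(O)cc2)oc2cc(O)cc(O)c2c1=O
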